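In tetralin numbering (guaiacyl ring on C1, C9 and C9' on C2 and C3, C4 the CH2) the target is an isomer of coniferyl plus sinapyl alcohol: guaiacyl–C1–C2–C9 and ring A–C4–C3–C9' joined through C2–C3 and C1–C8a, with C8a ortho and para to the C8 and C6 methoxy groups. Both bonds are disconnected together. The key step, a redox-neutral photoredox radical-cation [4+2] isomerisation, forms them, closes ring B plus a temporary ten-membered dilactone and sets C1, C2 and C3. Its precursor holds O-benzylconiferyl and O-pivaloylsinapyl alcohol as the two ester arms of tartaric acid acetonide, whose C2-symmetric backbone must select the alkene faces.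

Key step: step 7

Remarks on the chemistry
- Structure check: CIP analysis of the target SMILES gives 1S,2R,3R, with H1/H2 and H2/H3 trans. The key-step precursor and product are isomers (C40H46O12). The three tetralin centres of the bridged product map unchanged onto the target.
- The aryl pivalate goes on before the carboxyl reduction, and the reductant is borohydride. An aryl ester would not survive an aluminium hydride, and acylating a phenol next to an allylic alcohol is an avoidable selectivity problem.
- The trans-dioxolane diacid cannot close to a monomeric cyclic anhydride. Its two homotopic carboxyl groups are therefore differentiated by stoichiometry.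
- The tether is defined as the enantiomer that favours the 1S,2R,3R series. Because the tether is chiral, the other all-trans product would be a diastereomer that chromatography or crystallisation removes before tether cleavage, so the enantiopurity of the target does not depend on the level of induction. Both enantiomers of the tartrate ester are commercial.

Step 1
Reactants: 1 ferulic acid
Product: 2 benzyl (E)-3-[4-(benzyloxy)-3-methoxyphenyl]prop-2-enoate
Conditions: BnBr (2.3 equiv), K2CO3 (3 equiv), DMF, 60 °C
Reagents that add atoms: benzyl bromide, BrCc1ccccc1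
Why: Williamson etherification of the phenoxide and SN2 O-alkylation of the carboxylate run side by side, so phenol masking and ester formation cost one operation and the E-alkene is untouched.

Step 2
Reactants: 2 benzyl (E)-3-[4-(benzyloxy)-3-methoxyphenyl]prop-2-enoate
Product: 3 4-O-benzylconiferyl alcohol
Conditions: DIBAL-H (3 equiv), CH2Cl2, −78 → 0 °C; aq. Rochelle salt
Reagents that add atoms: none
Why: DIBAL-H reduces the α,β-unsaturated ester by 1,2-addition to the allylic alcohol, a standard monolignol preparation, and leaves the alkene geometry and the aryl benzyl ether intact.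

Step 3
Reactants: 4 sinapic acid
Product: 6 4-O-pivaloylsinapyl alcohol, via mixed pivalic anhydride 5 (not isolated)
Conditions: PivCl (2.3 equiv), Et3N (3 equiv), THF, 0 °C → rt; filter; NaBH4 (3 equiv), THF–H2O, 0 °C
Reagents that add atoms: pivaloyl chloride, CC(C)(C)C(=O)Cl
Why: Pivaloyl chloride acylates the phenol and turns the carboxyl group into mixed anhydride 5, whose unhindered cinnamoyl carbonyl is then reduced by borohydride (mixed-anhydride/NaBH4 reduction of an acid to the alcohol), while the aryl pivalate, shielded by tert-butyl and two ortho methoxy groups, should survive at 0 °C.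

Step 4
Reactants: 7 dimethyl trans-2,2-dimethyl-1,3-dioxolane-4,5-dicarboxylate (the enantiomer that gives 1S,2R,3R in step 7)
Product: 8 trans-2,2-dimethyl-1,3-dioxolane-4,5-dicarboxylic acid
Conditions: LiOH·H2O (2.3 equiv), THF–H2O, 0 °C → rt; cold 1 M HCl to pH 2, EtOAc extraction
Reagents that add atoms: lithium hydroxide, [Li+].[OH-] (its oxygen becomes a carboxyl oxygen)
Why: Ester saponification (BAc2); the trans-dioxolane is the more stable epimer, so the α-centres hold their configuration, and brief cold acidification spares the acetonide.

Step 5
Reactants: 8 trans-2,2-dimethyl-1,3-dioxolane-4,5-dicarboxylic acid (3 equiv); 6 4-O-pivaloylsinapyl alcohol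
Product: 9 mono(4-O-pivaloylsinapyl) half ester of the trans-diacid
Conditions: EDC·HCl (1.1 equiv), DMAP (0.1 equiv), THF–CH2Cl2, 0 °C → rt; NaHCO3 extraction, cold citric acid, EtOAc
Reagents that add atoms: none
Why: Steglich-type carbodiimide esterification with the cheap diacid in threefold excess and the carbodiimide limiting, so the alcohol meets almost only unesterified diacid; the two carboxyl groups are homotopic, so a single half ester results, and the water-soluble surplus diacid is washed out.

Step 6
Reactants: 9 mono(4-O-pivaloylsinapyl) half ester; 3 4-O-benzylconiferyl alcohol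
Product: 10 mixed 4-O-benzylconiferyl / 4-O-pivaloylsinapyl diester of the trans-diacid
Conditions: 3 (1.1 equiv), EDC·HCl (1.3 equiv), DMAP (0.1 equiv), CH2Cl2, 0 °C → rt
Reagents that add atoms: none
Why: A second Steglich esterification under near-neutral conditions attaches the more ionisable, electron-rich cinnamyl alcohol last, and pivalate, acetonide and both E-alkenes tolerate it.

Step 7
Reactants: 10 mixed 4-O-benzylconiferyl / 4-O-pivaloylsinapyl diester
Product: 11 tartrate-bridged all-trans aryltetralin (1S,2R,3R; tether trans)
Conditions: 9-mesityl-10-methylacridinium BF4 (5 mol %), PhSSPh (20 mol %), dry degassed DCE (2 mM), 4 Å MS, 450 nm LEDs, N2, rt; chromatography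
Reagents that add atoms: none
Why: Proposed new method: the excited acridinium takes one electron from the π system of lowest potential, the 4-benzyloxy-3-methoxystyrene arm, C3 of the other arm attacks its β-carbon C2, and the resulting 1,4-distonic radical cation holds the charge at C1 (para-benzyloxy donor) and the spin at C4 (its ring offers only an acylated, twisted para oxygen and two meta methoxy groups); C8a then adds to C1, the arenium proton passes to thiolate, PhSH delivers a hydrogen atom to C4, and the acridinyl radical reduces PhS• back to thiolate, so the step is an isomerisation that consumes nothing. The closest known reaction type is the acridinium/disulfide photoredox [4+2] dimerisation of β-substituted styrenes to 1-aryltetralins, whereas a crossed, tethered version and stereochemical relay from a tether are untested. The ten-membered dilactone closes by 10-exo-trig attack of the neutral alkene on the alkene radical cation (C1 and C4 stay outside that ring), aided by high dilution, two planar s-trans esters and the backbone restriction of the trans-dioxolane, and ring B closes by a six-membered intramolecular Friedel–Crafts alkylation, 6-exo-trig at the quinone-methide-like C1 cation with the C4a–C8a π bond inside the new ring. C2 and C3 are set together in the first bond formation: the trans relation requires both arms to offer faces of the same topicity, the pairing that a C2-symmetric tether favours, and the choice between the two such pairings rests on the hand of the dioxolane, whose O=C–C–C–C=O torsion (magnitude about 85° with both carboxyls pseudo-equatorial) splays the ester arms so that, in a simple C2-symmetric vector model, C9 and C9' are bridged with less angle strain by one sign of a large C9–C2–C3–C9' torsion, which stacks the two styrenes and, when negative, corresponds to 2R,3R. C1 is set afterwards by substrate control in the Friedel–Crafts closure, where the planar cation has lost all memory of alkene geometry and the guaiacyl ring should settle trans to the C2 substituent, pseudo-axial and clear of the peri C8 methoxy group. The step needs cross- rather than homo-coupling (tether plus 2 mM dilution), ring A rather than the guaiacyl ring as the nucleophile (protecting-group electronics place the cation at C1, and the two free ortho positions of ring A are equivalent, so no regioisomer can arise) and [4+2] rather than [2+2] (cyclobutane closure is reversible under the oxidising conditions whereas rearomatisation and hydrogen-atom transfer are not).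

Step 8
Reactants: 11 tartrate-bridged all-trans aryltetralin
Product: 12 4'-O-benzyl-8-methoxyisolariciresinol
Conditions: LiAlH4 (5 equiv), THF, 0 °C → rt; aq. Rochelle salt
Reagents that add atoms: none
Why: Lithium aluminium hydride reduces the two tether esters and the aryl pivalate by acyl–oxygen cleavage, which frees C9-OH, C9'-OH and the C7 phenol in one operation without touching any bond to C1, C2 or C3, and the tether leaves as water-soluble threitol acetonide.

Step 9
Reactants: 12 4'-O-benzyl-8-methoxyisolariciresinol
Product: 13 (+)-8-methoxyisolariciresinol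
Conditions: H2 (1 atm), 10% Pd/C, EtOH–EtOAc, rt
Reagents that add atoms: none
Why: Catalytic hydrogenolysis cleaves only the benzylic C–O bond of the aryl benzyl ether; the bonds from C1 to its two rings are C–C bonds and no other reducible group is present, so the stereocentres are preserved.

Compound list
1 | ferulic acid, (E)-3-(4-hydroxy-3-methoxyphenyl)prop-2-enoic acid | COc1cc(/C=C/C(=O)O)ccc1O | starting material
2 | benzyl (E)-3-[4-(benzyloxy)-3-methoxyphenyl]prop-2-enoate | COc1cc(/C=C/C(=O)OCc2ccccc2)ccc1OCc1ccccc1 | intermediate
3 | 4-O-benzylconiferyl alcohol, (E)-3-[4-(benzyloxy)-3-methoxyphenyl]prop-2-en-1-ol | COc1cc(/C=C/CO)ccc1OCc1ccccc1 | intermediate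
4 | sinapic acid, (E)-3-(4-hydroxy-3,5-dimethoxyphenyl)prop-2-enoic acid | COc1cc(/C=C/C(=O)O)cc(OC)c1O | starting material
5 | 4-O-pivaloylsinapic pivalic mixed anhydride (E) | COc1cc(/C=C/C(=O)OC(=O)C(C)(C)C)cc(OC)c1OC(=O)C(C)(C)C | intermediate
6 | 4-O-pivaloylsinapyl alcohol, 4-[(E)-3-hydroxyprop-1-enyl]-2,6-dimethoxyphenyl pivalate | COc1cc(/C=C/CO)cc(OC)c1OC(=O)C(C)(C)C | intermediate
7 | dimethyl trans-2,2-dimethyl-1,3-dioxolane-4,5-dicarboxylate (dimethyl 2,3-O-isopropylidenetartrate, one enantiomer; the SMILES omit its stereocentres throughout) | COC(=O)C1OC(C)(C)OC1C(=O)OC | starting material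
8 | trans-2,2-dimethyl-1,3-dioxolane-4,5-dicarboxylic acid | OC(=O)C1OC(C)(C)OC1C(=O)O | intermediate
9 | trans-5-{[(E)-3-(3,5-dimethoxy-4-pivaloyloxyphenyl)prop-2-enyl]oxycarbonyl}-2,2-dimethyl-1,3-dioxolane-4-carboxylic acid | COc1cc(/C=C/COC(=O)C2OC(C)(C)OC2C(=O)O)cc(OC)c1OC(=O)C(C)(C)C | intermediate
10 | trans-2,2-dimethyl-1,3-dioxolane-4,5-dicarboxylic acid 4-[(E)-3-(4-benzyloxy-3-methoxyphenyl)prop-2-enyl] 5-[(E)-3-(3,5-dimethoxy-4-pivaloyloxyphenyl)prop-2-enyl] diester | COc1cc(/C=C/COC(=O)C2OC(C)(C)OC2C(=O)OC/C=C/c2cc(OC)c(OC(=O)C(C)(C)C)c(OC)c2)ccc1OCc1ccccc1 | intermediate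
11 | (1S,2R,3R)-1-(4-benzyloxy-3-methoxyphenyl)-6,8-dimethoxy-7-pivaloyloxytetralin whose C9H2O (on C2) and C9'H2O (on C3) are esterified by the two carboxyl groups of the trans-dioxolane diacid (ten-membered dilactone trans-fused to ring B) | COc1cc([C@H]2c3c(cc(OC)c(OC(=O)C(C)(C)C)c3OC)C[C@H]3COC(=O)C4OC(C)(C)OC4C(=O)OC[C@H]23)ccc1OCc1ccccc1 | intermediate
12 | 4'-O-benzyl-8-methoxyisolariciresinol, (1S,2R,3R)-1-(4-benzyloxy-3-methoxyphenyl)-2,3-bis(hydroxymethyl)-6,8-dimethoxy-1,2,3,4-tetrahydronaphthalen-7-ol | COc1cc([C@H]2c3c(cc(OC)c(O)c3OC)C[C@@H](CO)[C@@H]2CO)ccc1OCc1ccccc1 | intermediate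
13 | (+)-8-methoxyisolariciresinol, (1S,2R,3R)-1-(4-hydroxy-3-methoxyphenyl)-2,3-bis(hydroxymethyl)-6,8-dimethoxy-1,2,3,4-tetrahydronaphthalen-7-ol | COc1cc([C@H]2c3c(cc(OC)c(O)c3OC)C[C@@H](CO)[C@@H]2CO)ccc1O | target

Total step count: 9.
Longest linear sequence: 6 steps (steps 3, 5, 6, 7, 8, 9). The ferulic branch (1, 2, 6–9) and the tartrate branch (4, 5, 6–9) are equally long.

Steps most likely to fail

1. Step 7.
- **What may go wrong:** Angle strain in the ten-membered closure, caused by the wide splay of the trans-dioxolane ester arms, may slow C2–C3 bond formation. Back electron transfer, E/Z isomerisation, intermolecular coupling, or capture of the radical cation or the C1 cation by thiolate or an ester carbonyl could then take over. Facial selection by the remote tether may also be weak.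
- **Fallback (known chemistry, from 6, back at 12):**
  - Hydrogenation of the alkene of 6 (H2, Pd/C, EtOAc) would give 3-[3,5-dimethoxy-4-(pivaloyloxy)phenyl]propan-1-ol F1.
  - Acylation with glyoxylic acid chloride p-toluenesulfonylhydrazone (PhNMe2, CH2Cl2, 0 °C) would give the glyoxylate tosylhydrazone ester F2. Et3N converts this in the same flask into the 3-arylpropyl diazoacetate F3.
  - Enantioselective intramolecular carbenoid C–H insertion follows, using the chiral dirhodium(II) carboxamidate Rh2(MPPIM)4 in refluxing CH2Cl2. The catalyst antipode is chosen to deliver the R product. This would give the (R)-β-benzyl-γ-butyrolactone F4 and fixes C3.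
  - Enolisation (LiHMDS, THF, −78 °C) and addition of 4-benzyloxy-3-methoxybenzaldehyde anti to the benzyl group would give the trans aldol adduct F5. This fixes C2, and both carbinol epimers are usable.
  - TFA in CH2Cl2 ionises the carbinol, and ring A closes onto the cation in a Friedel–Crafts cyclisation. This gives the all-trans aryltetralin lactone F6 and fixes C1.
  - LiAlH4 in THF reduces lactone and pivalate to 12.

2. Step 3.
- **What may go wrong:** Conjugate reduction of the cinnamoyl unit, disproportionation of the mixed anhydride before hydride delivery, hydride attack at the wrong carbonyl, or partial loss of the aryl pivalate could erode the one-pot sequence.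
- **Fallback (reduce first, protect afterwards; from 4, back at 6):**
  - Fischer esterification (MeOH, cat. H2SO4, reflux) would give methyl sinapate F7.
  - DIBAL-H (4 equiv, toluene, 0 °C) would give sinapyl alcohol F8.
  - Chemoselective acylation of the phenoxide under phase-transfer conditions (PivCl, aq. NaOH, CH2Cl2, Bu4NHSO4, 0 °C), where the neutral allylic alcohol does not compete, would give 6.

3. Step 5.
- **What may go wrong:** Re-activation of the half ester (double esterification), oligomeric anhydride formation from the excess diacid, or loss of the polar half ester during the acid–base work-up could defeat the stoichiometric differentiation.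
- **Fallback (convergent, not stepwise; from 8, back at 10, skipping 9):**
  - 8 is esterified in one flask with one equivalent each of 3 and 6 (EDC·HCl, DMAP, CH2Cl2, 0 °C → rt).
  - The statistical mixture holds 10 together with the symmetrical bis(4-O-pivaloylsinapyl) diester F9 and the symmetrical bis(4-O-benzylconiferyl) diester F10.
  - Each of these differs from 10 by exchange of a benzyl-ether arm for a pivalate arm, so they should separate on silica.

Further compounds
F1 | step 7 | 3-[3,5-dimethoxy-4-(pivaloyloxy)phenyl]propan-1-ol | COc1cc(CCCO)cc(OC)c1OC(=O)C(C)(C)C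
F2 | step 7 | 3-[3,5-dimethoxy-4-(pivaloyloxy)phenyl]propyl glyoxylate p-toluenesulfonylhydrazone | COc1cc(CCCOC(=O)/C=N/NS(=O)(=O)c2ccc(C)cc2)cc(OC)c1OC(=O)C(C)(C)C
F3 | step 7 | 3-[3,5-dimethoxy-4-(pivaloyloxy)phenyl]propyl diazoacetate | COc1cc(CCCOC(=O)C=[N+]=[N-])cc(OC)c1OC(=O)C(C)(C)C
F4 | step 7 | (4R)-4-{[3,5-dimethoxy-4-(pivaloyloxy)phenyl]methyl}oxolan-2-one | O=C1C[C@@H](Cc2cc(OC)c(OC(=O)C(C)(C)C)c(OC)c2)CO1
F5 | step 7 | (3S,4R)-3-{[4-(benzyloxy)-3-methoxyphenyl](hydroxy)methyl}-4-{[3,5-dimethoxy-4-(pivaloyloxy)phenyl]methyl}oxolan-2-one, carbinol epimers | O=C1[C@H](C(O)c2ccc(OCc3ccccc3)c(OC)c2)[C@@H](Cc2cc(OC)c(OC(=O)C(C)(C)C)c(OC)c2)CO1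
F6 | step 7 | all-trans (1S,2R,3R) 1-(4-benzyloxy-3-methoxyphenyl)-6,8-dimethoxy-7-pivaloyloxytetralin 2,3-fused γ-lactone (C9 carbonyl, C9' CH2O) | O=C1OC[C@@H]2Cc3cc(OC)c(OC(=O)C(C)(C)C)c(OC)c3[C@H](c3ccc(OCc4ccccc4)c(OC)c3)[C@@H]12
F7 | step 3 | methyl sinapate | COC(=O)/C=C/c1cc(OC)c(O)c(OC)c1
F8 | step 3 | sinapyl alcohol | COc1cc(/C=C/CO)cc(OC)c1O
F9 | step 5 | bis(4-O-pivaloylsinapyl) trans-2,2-dimethyl-1,3-dioxolane-4,5-dicarboxylate | COc1cc(/C=C/COC(=O)C2OC(C)(C)OC2C(=O)OC/C=C/c2cc(OC)c(OC(=O)C(C)(C)C)c(OC)c2)cc(OC)c1OC(=O)C(C)(C)C
F10 | step 5 | bis(4-O-benzylconiferyl) trans-2,2-dimethyl-1,3-dioxolane-4,5-dicarboxylate | COc1cc(/C=C/COC(=O)C2OC(C)(C)OC2C(=O)OC/C=C/c2ccc(OCc3ccccc3)c(OC)c2)ccc1OCc1ccccc1
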